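**Plan**

Cuts: the benzyl cap and the C6–O aroyl bond go first. The trans-8,9-diol is traced back through the 8α,9α-epoxide to a C8=C9 alkene. The seven-membered ring is then cut at C7–C8 and C9–C10, the cyclopropane at C10–C1/C10–C5, and the cyclopentene at C1=C5.
Enabling feature: in the seven-membered ring (C1, C5, C6, C7, C8, C9, C10), quaternary C1 lies between C5 and C10, C6 next to C5 is oxygenated, and C8–C9 is a two-carbon unit with one methyl branch. C1/C5/C10 can therefore be held as a cyclopropane fused to the five-membered ring, C6=C7 as a siloxyvinyl group on C5, and C8–C9 as a silylpropyne.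
Forward order: the five-membered ring comes first (ozonolysis and aldol re-closure of terpinen-4-ol), then the cyclopropane, then the seven-membered ring by a rhodium (5+2) cycloaddition. Oxygenation of C8/C9 and acylation of C6–OH follow.
Stereochemistry: C4 is bought with (S)-terpinen-4-ol. C1 comes from a carbinol-directed cyclopropanation whose temporary C6 centre is set by CBS reduction. C5 comes from face-selective protonation, C6 from hydride delivery by the C4 hydroxyl, and C9/C8 from C6–OH-directed epoxidation and invertive hydrolysis.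

Key step: step 11

Remark: daucane numbering is used (C1 quaternary ring-fusion carbon, C4 carbinol carbon bearing isopropyl, C5 ring-fusion CH, C6–C10 the rest of the seven-membered ring), β is the face of the C4 oxygen and the C1 methyl, and commercial (S)-(+)-terpinen-4-ol is assumed to be enantiopure.

Step 1
Reactants: 1 (S)-terpinen-4-ol
Product: 2 (S)-terpinen-4-yl triethylsilyl ether
Conditions: TESOTf, 2,6-lutidine, CH2Cl2, 0 °C → rt
Reagents that add atoms: triethylsilyl triflate, CC[Si](CC)(CC)OS(=O)(=O)C(F)(F)F
Why: Silyl triflate silylation is the reliable way to cap a hindered tertiary alcohol; C4 is untouched, and the bulky ether switches off hydroxyl direction to the β face and screens that face in steps 7 and 12.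

Step 2
Reactants: 2 (S)-terpinen-4-yl triethylsilyl ether
Product: 4 (S)-3-isopropyl-6-oxo-3-(triethylsilyloxy)heptanal, via secondary ozonide 3 (not isolated)
Conditions: O3, CH2Cl2, −78 °C; then Me2S, −78 °C → rt
Reagents that add atoms: ozone, [O-][O+]=O
Why: Ozonolysis with reductive work-up cleaves the only C=C bond to the 1,6-keto aldehyde, and the silyl ether and C4 are inert to ozone and Me2S.

Step 3
Reactants: 4 (S)-3-isopropyl-6-oxo-3-(triethylsilyloxy)heptanal
Product: 5 (R)-5-isopropyl-2-methyl-5-(triethylsilyloxy)cyclopent-1-ene-1-carbaldehyde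
Conditions: piperidine, AcOH (cat.), toluene, 60 °C
Reagents that add atoms: none
Why: Amine–acid catalysed intramolecular aldol condensation: the enamine of the aldehyde attacks the methyl ketone in a 5-exo-trig closure (C5–C1) and loss of water gives the conjugated enal, the established outcome for 6-oxoheptanals, while the near-neutral buffer and the poor silanolate leaving group should spare the β-silyloxy group.

Step 4
Reactants: 5 (R)-5-isopropyl-2-methyl-5-(triethylsilyloxy)cyclopent-1-ene-1-carbaldehyde; 6 methylmagnesium bromide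
Product: 7 1-[(5R)-5-isopropyl-2-methyl-5-(triethylsilyloxy)cyclopent-1-en-1-yl]ethanol (both C6 epimers)
Conditions: MeMgBr, THF, −78 → 0 °C; aq. work-up
Reagents that add atoms: methylmagnesium bromide (6), C[Mg]Br
Why: Grignard 1,2-addition to the enal installs C7; the new C6 centre forms without control, which is harmless because step 5 erases it.

Step 5
Reactants: 7 1-[(5R)-5-isopropyl-2-methyl-5-(triethylsilyloxy)cyclopent-1-en-1-yl]ethanol
Product: 8 1-[(5R)-5-isopropyl-2-methyl-5-(triethylsilyloxy)cyclopent-1-en-1-yl]ethanone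
Conditions: Dess–Martin periodinane, CH2Cl2, 0 °C → rt
Reagents that add atoms: none
Why: Dess–Martin oxidation converges both allylic epimers on one enone under mild conditions that leave the silyl ether and the tetrasubstituted alkene alone.

Step 6
Reactants: 8 1-[(5R)-5-isopropyl-2-methyl-5-(triethylsilyloxy)cyclopent-1-en-1-yl]ethanone
Product: 9 (1R)-1-[(5R)-5-isopropyl-2-methyl-5-(triethylsilyloxy)cyclopent-1-en-1-yl]ethanol (6R)
Conditions: (S)-2-methyl-CBS-oxazaborolidine (20 mol %), BH3·SMe2, THF, −20 °C; aq. work-up
Reagents that add atoms: none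
Why: Corey–Bakshi–Shibata reduction: the (S)-oxazaborolidine tells the bulky cyclopentenyl group from methyl, as with aryl and alkenyl methyl ketones, and should give the 6R carbinol by reagent control, the tetrasubstituted alkene being too hindered for hydroboration.

Step 7
Reactants: 9 (6R)-allylic alcohol; 10 diiodomethane
Product: 11 (1R)-1-[(1S,2R,5R)-2-isopropyl-5-methyl-2-(triethylsilyloxy)bicyclo[3.1.0]hexan-1-yl]ethanol (C10 methylene α, C1 methyl β)
Conditions: Et2Zn, CH2I2, DME, CH2Cl2, −10 °C → rt
Reagents that add atoms: diiodomethane (10), ICI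
Why: Hydroxyl-directed Simmons–Smith cyclopropanation (Furukawa reagent): allylic 1,3-strain with the C1 methyl turns C6–H into the alkene plane, which places the zinc alkoxide of the 6R carbinol on the α face, so CH2 (C10) is delivered there, anti to the C4 silyloxy group, and sets C1 and C5 together.

Step 8
Reactants: 11 cyclopropyl carbinol
Product: 12 1-[(1R,2R,5R)-2-isopropyl-5-methyl-2-(triethylsilyloxy)bicyclo[3.1.0]hexan-1-yl]ethanone
Conditions: Dess–Martin periodinane, CH2Cl2, 0 °C → rt
Reagents that add atoms: none
Why: Dess–Martin oxidation removes the auxiliary C6 centre and gives the cyclopropyl methyl ketone, and no acid strong enough to open the cyclopropylcarbinyl system is present.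

Step 9
Reactants: 12 cyclopropyl methyl ketone
Product: 13 (1S,2R,5R)-1-[1-(tert-butyldimethylsilyloxy)vinyl]-2-isopropyl-5-methyl-2-(triethylsilyloxy)bicyclo[3.1.0]hexane
Conditions: TBSOTf, Et3N, CH2Cl2, 0 °C
Reagents that add atoms: tert-butyldimethylsilyl triflate, CC(C)(C)[Si](C)(C)OS(=O)(=O)C(F)(F)F
Why: Soft enolisation with silyl triflate and amine; C5 is quaternary, so only the methyl group (C7) can enolise and a single enol silane results.

Step 10
Reactants: 14 prop-1-yn-1-ylmagnesium bromide; 15 benzylchlorodimethylsilane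
Product: 16 benzyldimethyl(prop-1-yn-1-yl)silane
Conditions: THF, 0 °C → rt
Reagents that add atoms: prop-1-yn-1-ylmagnesium bromide (14), CC#C[Mg]Br; benzylchlorodimethylsilane (15), C[Si](C)(Cl)Cc1ccccc1
Why: Substitution of a chlorosilane by an alkynyl Grignard reagent; the benzyldimethylsilyl group is chosen because it is bulky enough to steer the cycloaddition yet leaves later with fluoride, so that no strong acid is ever needed near the tertiary C4 carbinol.

Step 11
Reactants: 13 ring-fused 1-(1-siloxyvinyl)cyclopropane; 16 benzyldimethyl(prop-1-yn-1-yl)silane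
Product: 17 (1R,4R)-9-(benzyldimethylsilyl)-6-(tert-butyldimethylsilyloxy)-4-(triethylsilyloxy)dauca-5,8-diene
Conditions: [Rh(CO)2Cl]2 (5 mol %), 16 (3 equiv), ClCH2CH2Cl, 70 °C
Reagents that add atoms: benzyldimethyl(prop-1-yn-1-yl)silane (16), CC#C[Si](C)(C)Cc1ccccc1
Why: [Rh(CO)2Cl]2 supplies monovalent rhodium, which binds the electron-rich C6=C7 bond of 13 and inserts into the neighbouring strained C5–C10 bond to give a trivalent rhodacycle with an allyl unit over C5–C6–C7 and a σ bond to C10; alkyne 16 then inserts at C7 (C7–C8) and reductive elimination joins C9 to C10. The closest known reaction type is the intermolecular (5+2) cycloaddition of oxygen-substituted and 1-substituted vinylcyclopropanes with alkynes under this same catalyst, of which ring-fused 13 is a crowded member. The seven-membered ring is closed on the metal, by reductive elimination from an eight-membered rhodacycle, so no endo or exo attack of a free chain end is involved. No stereocentre is created: C5 becomes trigonal, while C1 and C4 are spectators and keep their configuration. Cleavage of C5–C10 rather than C5–C1 is expected because C10 is the only unsubstituted cyclopropane carbon and gives a primary Rh–C bond, because opening the ring-fusion bond would lead to a bridged bridgehead alkene, and because quaternary C1 leaves the rhodacycle no β-hydrogen to lose. Methyl on C8 and silicon on C9 are expected because the bulky silyl group stays away from the C7–C8 bond made in the insertion, and the silylalkyne is also slow to oligomerise.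

Step 12
Reactants: 17 siloxy diene
Product: 19 9-(benzyldimethylsilyl)-4β-hydroxy-5αH-dauc-8-en-6-one, via 4-O-triethylsilyl ketone 18 (not isolated)
Conditions: HF·pyridine, pyridine, THF, 0 °C → rt
Reagents that add atoms: none
Why: Fluoride-assisted cleavage of a silyl enol ether and a silyl ether: the enol silane goes first and C5 should be protonated from the α face because the β face is covered by the C4 triethylsilyloxy group and the C1 methyl, giving the trans-fused ketone, which after loss of the triethylsilyl group is held by a C4–OH···O=C6 hydrogen bond, while the pyridine buffer should prevent β-elimination, migration of the β,γ double bond and attack on the C–Si bonds.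

Step 13
Reactants: 19 β-hydroxy ketone
Product: 20 9-(benzyldimethylsilyl)dauc-8-ene-4β,6α-diol
Conditions: Me4NBH(OAc)3, MeCN–AcOH (1:1), −30 → −20 °C
Reagents that add atoms: none
Why: Evans–Saksena reduction: the borohydride exchanges an acetate for the β-oriented C4 hydroxyl and hands its hydride to the β face of C6 through a six-membered transition state, which sets the 6α-alcohol, and the vinylsilane is inert.

Step 14
Reactants: 20 silylated diol
Product: 21 dauc-8-ene-4β,6α-diol (jaeschkeanadiol)
Conditions: n-Bu4NF, wet THF, rt → 50 °C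
Reagents that add atoms: none
Why: Fluoride-promoted protodesilylation of a benzyldimethylsilyl alkene: fluoride expels the benzyl group and the activated silicon is then replaced by a proton without moving the double bond, and the diol holds no base-sensitive group.

Step 15
Reactants: 21 jaeschkeanadiol
Product: 22 8α,9α-epoxydaucane-4β,6α-diol
Conditions: VO(acac)2 (5 mol %), t-BuOOH, CH2Cl2, 0 °C → rt
Reagents that add atoms: tert-butyl hydroperoxide, CC(C)(C)OO
Why: Vanadium-catalysed hydroxyl-directed epoxidation: the vanadate ester of the homoallylic 6α-hydroxyl carries the peroxide to the α face of the only alkene and so sets C8 and C9 of the 8α,9α-epoxide.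

Step 16
Reactants: 22 epoxy diol; 23 4-(benzyloxy)benzoic acid
Product: 24 8α,9α-epoxy-4β-hydroxydaucan-6α-yl 4-(benzyloxy)benzoate
Conditions: DCC, DMAP, CH2Cl2, rt
Reagents that add atoms: 4-(benzyloxy)benzoic acid (23), OC(=O)c1ccc(OCc2ccccc2)cc1
Why: Steglich esterification acylates the secondary C6 hydroxyl, the tertiary C4 hydroxyl being too hindered, and the epoxide tolerates the neutral conditions.

Step 17
Reactants: 24 epoxy ester
Product: 25 4β,8β,9α-trihydroxydaucan-6α-yl 4-(benzyloxy)benzoate
Conditions: HClO4 (cat.), THF–H2O, 0 °C → rt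
Reagents that add atoms: water, O
Why: Acid-catalysed epoxide hydrolysis: water attacks the protonated epoxide at tertiary C8, which carries more positive charge, from the β face with inversion, while C9 keeps its α oxygen and is shielded from β attack by neopentyl C10 and the C1 methyl, so the 8β,9α-trans-diol should result, and the α-placed ester cannot take part from the rear.

Step 18
Reactants: 25 benzyl-protected triol ester
Product: 26 4β,8β,9α-trihydroxydaucan-6α-yl 4-hydroxybenzoate (CNP0197754.1)
Conditions: H2 (1 atm), Pd/C, EtOAc, rt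
Reagents that add atoms: none
Why: Hydrogenolysis of the benzyl aryl ether over Pd/C; no alkene is left, the ester and alcohols are inert, and no stereocentre is touched.

**Compound list**

1 | (S)-(+)-terpinen-4-ol, (1S)-4-methyl-1-(propan-2-yl)cyclohex-3-en-1-ol | CC(C)[C@@]1(O)CC=C(C)CC1 | starting material
2 | (S)-terpinen-4-yl triethylsilyl ether | CC(C)[C@@]1(O[Si](CC)(CC)CC)CC=C(C)CC1 | intermediate
3 | secondary ozonide of 2 (1,2,4-trioxolane across the former C=C, acetal centres undefined) | CC(C)[C@@]1(O[Si](CC)(CC)CC)CC2OOC(C)(O2)CC1 | intermediate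
4 | (S)-3-isopropyl-6-oxo-3-(triethylsilyloxy)heptanal | CC(C)[C@@](O[Si](CC)(CC)CC)(CC=O)CCC(C)=O | intermediate
5 | (R)-5-isopropyl-2-methyl-5-(triethylsilyloxy)cyclopent-1-ene-1-carbaldehyde | CC(C)[C@]1(O[Si](CC)(CC)CC)CCC(C)=C1C=O | intermediate
6 | methylmagnesium bromide | C[Mg]Br | starting material
7 | 1-[(5R)-5-isopropyl-2-methyl-5-(triethylsilyloxy)cyclopent-1-en-1-yl]ethanol, both C6 epimers | CC(C)[C@]1(O[Si](CC)(CC)CC)CCC(C)=C1C(C)O | intermediate
8 | 1-[(5R)-5-isopropyl-2-methyl-5-(triethylsilyloxy)cyclopent-1-en-1-yl]ethanone | CC(C)[C@]1(O[Si](CC)(CC)CC)CCC(C)=C1C(C)=O | intermediate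
9 | (1R)-1-[(5R)-5-isopropyl-2-methyl-5-(triethylsilyloxy)cyclopent-1-en-1-yl]ethanol | CC(C)[C@]1(O[Si](CC)(CC)CC)CCC(C)=C1[C@@H](C)O | intermediate
10 | diiodomethane | ICI | starting material
11 | (1R)-1-[(1S,2R,5R)-2-isopropyl-5-methyl-2-(triethylsilyloxy)bicyclo[3.1.0]hexan-1-yl]ethanol | CC(C)[C@]1(O[Si](CC)(CC)CC)CC[C@]2(C)C[C@]12[C@@H](C)O | intermediate
12 | 1-[(1R,2R,5R)-2-isopropyl-5-methyl-2-(triethylsilyloxy)bicyclo[3.1.0]hexan-1-yl]ethanone | CC(C)[C@]1(O[Si](CC)(CC)CC)CC[C@]2(C)C[C@]12C(C)=O | intermediate
13 | (1S,2R,5R)-1-[1-(tert-butyldimethylsilyloxy)vinyl]-2-isopropyl-5-methyl-2-(triethylsilyloxy)bicyclo[3.1.0]hexane | CC(C)[C@]1(O[Si](CC)(CC)CC)CC[C@]2(C)C[C@]12C(=C)O[Si](C)(C)C(C)(C)C | intermediate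
14 | prop-1-yn-1-ylmagnesium bromide | CC#C[Mg]Br | starting material
15 | benzylchlorodimethylsilane | C[Si](C)(Cl)Cc1ccccc1 | starting material
16 | benzyldimethyl(prop-1-yn-1-yl)silane | CC#C[Si](C)(C)Cc1ccccc1 | intermediate
17 | (1R,4R)-9-(benzyldimethylsilyl)-6-(tert-butyldimethylsilyloxy)-4-(triethylsilyloxy)dauca-5,8-diene | CC(C)[C@]1(O[Si](CC)(CC)CC)CC[C@]2(C)CC([Si](C)(C)Cc3ccccc3)=C(C)CC(O[Si](C)(C)C(C)(C)C)=C12 | intermediate
18 | 9-(benzyldimethylsilyl)-4β-(triethylsilyloxy)-5αH-dauc-8-en-6-one | CC(C)[C@]1(O[Si](CC)(CC)CC)CC[C@]2(C)CC([Si](C)(C)Cc3ccccc3)=C(C)CC(=O)[C@H]21 | intermediate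
19 | 9-(benzyldimethylsilyl)-4β-hydroxy-5αH-dauc-8-en-6-one | CC(C)[C@]1(O)CC[C@]2(C)CC([Si](C)(C)Cc3ccccc3)=C(C)CC(=O)[C@H]21 | intermediate
20 | 9-(benzyldimethylsilyl)dauc-8-ene-4β,6α-diol | CC(C)[C@]1(O)CC[C@]2(C)CC([Si](C)(C)Cc3ccccc3)=C(C)C[C@H](O)[C@H]21 | intermediate
21 | dauc-8-ene-4β,6α-diol (jaeschkeanadiol) | CC(C)[C@]1(O)CC[C@]2(C)CC=C(C)C[C@H](O)[C@H]21 | intermediate
22 | 8α,9α-epoxydaucane-4β,6α-diol | CC(C)[C@]1(O)CC[C@]2(C)C[C@@H]3O[C@]3(C)C[C@H](O)[C@H]21 | intermediate
23 | 4-(benzyloxy)benzoic acid | OC(=O)c1ccc(OCc2ccccc2)cc1 | starting material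
24 | 8α,9α-epoxy-4β-hydroxydaucan-6α-yl 4-(benzyloxy)benzoate | CC(C)[C@]1(O)CC[C@]2(C)C[C@@H]3O[C@]3(C)C[C@H](OC(=O)c4ccc(OCc5ccccc5)cc4)[C@H]21 | intermediate
25 | 4β,8β,9α-trihydroxydaucan-6α-yl 4-(benzyloxy)benzoate | CC(C)[C@]1(O)CC[C@]2(C)C[C@H](O)[C@@](C)(O)C[C@H](OC(=O)c3ccc(OCc4ccccc4)cc3)[C@H]21 | intermediate
26 | 4β,8β,9α-trihydroxydaucan-6α-yl 4-hydroxybenzoate, (1R,4R,5S,6S,8S,9S) | CC(C)[C@]1(O)CC[C@]2(C)C[C@H](O)[C@@](C)(O)C[C@H](OC(=O)c3ccc(O)cc3)[C@H]21 | target

**Step count**

Total step count: 18. Longest linear sequence: 17 (steps 1–9 and 11–18; step 10 is a side branch).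

**Steps most likely to fail**

**Step 11.** What may go wrong:
- Rhodium may be slow to enter the C5–C10 bond because C5 sits between two fully substituted carbons.
- Isomerisation of the vinylcyclopropane to a cyclopentene, or loss of the enol silane, could then overtake alkyne capture.
- The orientation of the alkyne could also erode.

The fallback closes the ring by metathesis instead of cycloaddition. It sets out from 5 and returns at 21. Allylmagnesium bromide adds to enal 5 to give the dienol F1. Anionic oxy-Cope rearrangement (KH, 18-crown-6, THF, cold quench to spare the β-silyloxy group) moves the allyl group to C1 on the α face, away from the silyloxy group. Protonation of the enolate then gives the trans-configured aldehyde F2. 2-Methylallylmagnesium chloride adds to give the 6α-carbinol F3. Ring-closing metathesis with the second-generation Grubbs catalyst closes C8=C9 and gives 4-O-triethylsilyl jaeschkeanadiol F4. n-Bu4NF then frees the C4 hydroxyl to give 21.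

**Step 12.** What may go wrong:
- Facial selectivity in the protonation of C5 may be poor, since both faces of the tetrasubstituted enol carry substituents.
- Later equilibration is not an option, because enolisation towards C7 would let the β,γ double bond drift into conjugation.

The fallback sets C5 and C6 in one syn addition. It sets out from 17 and returns at 21. CsF and PhNTf2 convert the enol silane regiospecifically into the enol triflate F5. Pd(OAc)2, PPh3, HCO2H and Et3N reduce it to the 6-unsubstituted 5,8-diene F6. BH3·THF followed by NaOH/H2O2 adds H to C5 and OH to C6 on the same face. The much larger borane is pushed to the α face by the silyloxy group and the angular methyl, and the fully substituted vinylsilane stays inert. This gives the 6α-alcohol F7. n-Bu4NF removes the triethylsilyl and benzyldimethylsilyl groups together to give 21.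

**Step 7.** What may go wrong:
- Methylene transfer to the tetrasubstituted alkene next to quaternary C4 may be sluggish.
- Facial selectivity may be poor if crowding by C4 disturbs the carbinol conformer on which the direction relies.

The fallback replaces substrate direction by reagent control. It sets out from 5 and returns at 12. i-Bu2AlH reduces enal 5 to the primary allylic alcohol F8. Charette asymmetric cyclopropanation follows, using Zn(CH2I)2 and (4S,5S)-2-butyl-N,N,N',N'-tetramethyl-1,3,2-dioxaborolane-4,5-dicarboxamide, the ligand enantiomer that the empirical model assigns to the α face. It gives the cyclopropylmethanol F9. Dess–Martin oxidation gives the cyclopropanecarbaldehyde F10. Methylmagnesium bromide 6 gives the carbinol mixture F11, and a second Dess–Martin oxidation gives 12.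

**Further compounds**

F1 | step 11 | 1-[(5R)-5-isopropyl-2-methyl-5-(triethylsilyloxy)cyclopent-1-en-1-yl]but-3-en-1-ol, both C6 epimers | CC(C)[C@]1(O[Si](CC)(CC)CC)CCC(C)=C1C(O)CC=C
F2 | step 11 | 2α-allyl-5α-isopropyl-2β-methyl-5β-(triethylsilyloxy)cyclopentane-1β-carbaldehyde | CC(C)[C@]1(O[Si](CC)(CC)CC)CC[C@](C)(CC=C)[C@H]1C=O
F3 | step 11 | 6α-carbinol from addition of the 2-methylallyl group to F2 | CC(C)[C@]1(O[Si](CC)(CC)CC)CC[C@](C)(CC=C)[C@H]1[C@@H](O)CC(C)=C
F4 | step 11 | 4-O-triethylsilyl jaeschkeanadiol | CC(C)[C@]1(O[Si](CC)(CC)CC)CC[C@]2(C)CC=C(C)C[C@H](O)[C@H]21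
F5 | step 12 | 9-(benzyldimethylsilyl)-4-(triethylsilyloxy)dauca-5,8-dien-6-yl triflate | CC(C)[C@]1(O[Si](CC)(CC)CC)CC[C@]2(C)CC([Si](C)(C)Cc3ccccc3)=C(C)CC(OS(=O)(=O)C(F)(F)F)=C12
F6 | step 12 | 9-(benzyldimethylsilyl)-4-(triethylsilyloxy)dauca-5,8-diene | CC(C)[C@]1(O[Si](CC)(CC)CC)CC[C@]2(C)CC([Si](C)(C)Cc3ccccc3)=C(C)CC=C12
F7 | step 12 | 9-(benzyldimethylsilyl)-4β-(triethylsilyloxy)dauc-8-en-6α-ol | CC(C)[C@]1(O[Si](CC)(CC)CC)CC[C@]2(C)CC([Si](C)(C)Cc3ccccc3)=C(C)C[C@H](O)[C@H]21
F8 | step 7 | [(5R)-5-isopropyl-2-methyl-5-(triethylsilyloxy)cyclopent-1-en-1-yl]methanol | CC(C)[C@]1(O[Si](CC)(CC)CC)CCC(C)=C1CO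
F9 | step 7 | [2-isopropyl-5-methyl-2-(triethylsilyloxy)bicyclo[3.1.0]hexan-1-yl]methanol, methylene α | CC(C)[C@]1(O[Si](CC)(CC)CC)CC[C@]2(C)C[C@]12CO
F10 | step 7 | 2-isopropyl-5-methyl-2-(triethylsilyloxy)bicyclo[3.1.0]hexane-1-carbaldehyde, methylene α | CC(C)[C@]1(O[Si](CC)(CC)CC)CC[C@]2(C)C[C@]12C=O
F11 | step 7 | 1-[2-isopropyl-5-methyl-2-(triethylsilyloxy)bicyclo[3.1.0]hexan-1-yl]ethanol, methylene α, both C6 epimers | CC(C)[C@]1(O[Si](CC)(CC)CC)CC[C@]2(C)C[C@]12C(C)O
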